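**Retrosynthetic overview**
1. Target 44 ⇐ acetate 43 ⇐ cyclohexenone 41: the end game is a PMB→acetyl exchange at C10′ and acid removal of one TBS and two acetonides; the only ring (the cyclohexenone) is closed last, by RCM of dienone 40.
2. Dienone 40 ⇐ Weinreb amide 38 (vinyl Grignard) ⇐ Arndt–Eistert homologation of acid 34 ⇐ Evans syn-aldol of imide 27 with acrolein, which sets ring C4/C5.
3. Imide 27 ⇐ HWE olefination/hydrogenation on the C1′ aldehyde 25 of the protected polyol 23.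
4. Polyol 23 ⇐ key intermolecular 1,5-anti boron aldol of methyl ketone 8 (C7′–C10′ plus tail) with aldehyde 16 (C1′–C6′, from the commercial statin diol block), then 1,3-syn reduction.
5. Ketone 8 ⇐ Brown allylation, PMB protection and Wacker oxidation on 13-phenyltridecanal 4 (from 11-bromoundecan-1-ol and PhCH2CH2MgBr).

**Assumption and notation (one line each)**
- Assumption: the statin intermediate tert-butyl 2-[(4R,6S)-6-(hydroxymethyl)-2,2-dimethyl-1,3-dioxan-4-yl]acetate, (R)-4-benzyl-2-oxazolidinone and (−)-Ipc2BOMe are taken as cheap commercial materials.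
- Locants: ring C1 (C=O) to C6 as in the target (C4 = CHOH, C5 carries the chain); chain C1′ (CH2 on C5) to C10′ (CH–OAc); tail = (CH2)12Ph. "Target configuration" means the same spatial arrangement as in 44; formal CIP letters of intermediates can differ, and the SMILES are authoritative.
- Conjugate-base salts of reactants (alkoxides, lithiated oxazolidinone, phosphonate anion) are not numbered separately; all other in-flask intermediates are.

**Route**

Step 1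
Reactants: 1 11-bromoundecan-1-ol; 2 (2-phenylethyl)magnesium bromide
Product: 3 13-phenyltridecan-1-ol
Conditions: 2 (3 eq), Li2CuCl4 (3 mol%), THF, −78 °C → rt; 1 M HCl
Reagents that add atoms: none
Why: Kochi-type Cu-catalysed sp3–sp3 Grignard cross-coupling; the first equivalent of 2 only deprotonates the OH, so the primary bromide couples cleanly.

Step 2
Reactants: 3 13-phenyltridecan-1-ol
Product: 4 13-phenyltridecanal
Conditions: TEMPO (10 mol%), PhI(OAc)2 (1.1 eq), CH2Cl2, rt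
Reagents that add atoms: none
Why: TEMPO/oxoammonium oxidation of a primary alcohol stops at the aldehyde.

Step 3
Reactants: 4 13-phenyltridecanal
Product: 6 (4R)-16-phenylhexadec-1-en-4-ol, via diisopinocampheylborinate ester 5 (not isolated)
Conditions: (−)-Ipc2BOMe (1.3 eq), allylMgBr (1.25 eq), Et2O, 0 °C → rt; then 4, −78 °C; 3 M NaOH, 30% H2O2, rt
Reagents that add atoms: allylmagnesium bromide, C=CC[Mg]Br (allyl transferred through the borane made from (−)-B-methoxydiisopinocampheylborane, COB([C@@H]1C[C@@H]2C[C@H]([C@H]1C)C2(C)C)[C@@H]1C[C@@H]2C[C@H]([C@H]1C)C2(C)C, whose boron stays only in 5)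
Why: Brown asymmetric allylboration; the (+)-α-pinene-derived allylborane adds through a closed chair transition state to the Si face of the aliphatic aldehyde, setting C10′ as R.

Step 4
Reactants: 6 (4R)-16-phenylhexadec-1-en-4-ol
Product: 7 (4R)-4-[(4-methoxybenzyl)oxy]-16-phenylhexadec-1-ene
Conditions: NaH, PMBCl, Bu4NI (cat.), THF/DMF, 0 °C → rt
Reagents that add atoms: 4-methoxybenzyl chloride, COc1ccc(CCl)cc1
Why: Williamson etherification leaves the carbinol centre untouched and installs the β-PMB ether needed for 1,5-anti induction.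

Step 5
Reactants: 7 (4R)-4-[(4-methoxybenzyl)oxy]-16-phenylhexadec-1-ene
Product: 8 (4R)-4-[(4-methoxybenzyl)oxy]-16-phenylhexadecan-2-one
Conditions: PdCl2 (10 mol%), CuCl (1 eq), O2 (1 atm), DMF/H2O 7:1, rt
Reagents that add atoms: water, O (O2 is the terminal oxidant)
Why: Tsuji–Wacker oxidation converts the terminal alkene into the methyl ketone with Markovnikov selectivity.

Step 6
Reactants: 9 (4R)-4-benzyl-1,3-oxazolidin-2-one; 10 bromoacetyl bromide
Product: 11 (4R)-4-benzyl-3-(bromoacetyl)-1,3-oxazolidin-2-one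
Conditions: n-BuLi (1.0 eq), THF, −78 °C; then 10, −78 → 0 °C
Reagents that add atoms: none
Why: N-acylation of the lithiated oxazolidinone; the acyl bromide reacts far faster than the alkyl bromide.

Step 7
Reactants: 11 (4R)-4-benzyl-3-(bromoacetyl)-1,3-oxazolidin-2-one
Product: 12 diethyl {2-[(4R)-4-benzyl-2-oxo-1,3-oxazolidin-3-yl]-2-oxoethyl}phosphonate
Conditions: P(OEt)3 (1.5 eq), neat, 60 °C
Reagents that add atoms: triethyl phosphite, CCOP(OCC)OCC
Why: Michaelis–Arbuzov reaction of the activated α-bromo imide.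

Step 8
Reactants: 13 tert-butyl 2-[(4R,6S)-6-(hydroxymethyl)-2,2-dimethyl-1,3-dioxan-4-yl]acetate
Product: 14 tert-butyl 2-[(4R,6S)-6-{[(tert-butyldiphenylsilyl)oxy]methyl}-2,2-dimethyl-1,3-dioxan-4-yl]acetate
Conditions: TBDPSCl, imidazole, DMF, rt
Reagents that add atoms: tert-butyl(chloro)diphenylsilane, CC(C)(C)[Si](Cl)(c1ccccc1)c1ccccc1
Why: Imidazole-mediated silylation of the primary alcohol uses no strong base, so the β-alkoxy ester does not eliminate.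

Step 9
Reactants: 14 tert-butyl 2-[(4R,6S)-6-{[(tert-butyldiphenylsilyl)oxy]methyl}-2,2-dimethyl-1,3-dioxan-4-yl]acetate
Product: 16 2-[(4R,6S)-6-{[(tert-butyldiphenylsilyl)oxy]methyl}-2,2-dimethyl-1,3-dioxan-4-yl]acetaldehyde, via aluminium hemiacetal 15 (not isolated)
Conditions: DIBAL-H (1.15 eq), CH2Cl2, −78 °C; MeOH, aq. Rochelle salt
Reagents that add atoms: none
Why: Partial ester reduction with DIBAL-H; the aluminium hemiacetal of the bulky tert-butyl ester is stable at −78 °C and collapses to the aldehyde only on work-up.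

Step 10
Reactants: 8 (4R)-4-[(4-methoxybenzyl)oxy]-16-phenylhexadecan-2-one; 16 2-[(4R,6S)-6-{[(tert-butyldiphenylsilyl)oxy]methyl}-2,2-dimethyl-1,3-dioxan-4-yl]acetaldehyde
Product: 19 C6′-hydroxy-C8′-ketone aldol adduct, via boron enolate 17 (not isolated), via boron aldolate 18 (not isolated)
Conditions: 8, n-Bu2BOTf (1.2 eq), i-Pr2NEt (1.4 eq), Et2O, −78 °C; then 16, −78 °C; pH 7 buffer, MeOH, 30% H2O2, 0 °C
Reagents that add atoms: dibutylboron triflate, CCCCB(CCCC)OS(=O)(=O)C(F)(F)F (boron only in 17 and 18)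
Why: 1,5-anti boron aldol; the dibutylboron enolate of the β-PMB-oxy methyl ketone adds anti to the C10′ ether, and the β-alkoxy aldehyde has little bias in boron aldols, so C6′ is formed 1,5-anti to C10′.

Step 11
Reactants: 19 C6′-hydroxy-C8′-ketone aldol adduct
Product: 22 C6′/C8′ syn-diol, via diethylboron chelate 20 (not isolated), via sodium cyclic diethylborate 21 (not isolated)
Conditions: Et2BOMe (1.1 eq), THF/MeOH 4:1, −78 °C; NaBH4, −78 °C; pH 7 buffer, 30% H2O2, 0 °C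
Reagents that add atoms: diethylmethoxyborane, CCB(CC)OC (boron only in 20 and 21)
Why: Narasaka–Prasad reduction; the six-membered boron chelate takes external axial hydride to give the 1,3-syn diol (C8′ syn to C6′, hence anti to C10′).

Step 12
Reactants: 22 C6′/C8′ syn-diol
Product: 23 2′,4′:6′,8′-bis-acetonide (1′-OTBDPS; 10′-OPMB)
Conditions: 2,2-dimethoxypropane, PPTS (cat.), CH2Cl2, rt
Reagents that add atoms: 2,2-dimethoxypropane, COC(C)(C)OC
Why: Acid-catalysed transketalisation under thermodynamic control gives the chair syn-1,3-diol acetonide.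

Step 13
Reactants: 23 2′,4′:6′,8′-bis-acetonide (1′-OTBDPS; 10′-OPMB)
Product: 24 C1′ primary alcohol
Conditions: TBAF (1.2 eq), THF, 0 °C → rt; aq. NH4Cl
Reagents that add atoms: none
Why: Fluoride-mediated desilylation; the PMB ether and ketals are inert.

Step 14
Reactants: 24 C1′ primary alcohol
Product: 25 C1′ aldehyde
Conditions: TEMPO (10 mol%), PhI(OAc)2 (1.2 eq), CH2Cl2, rt
Reagents that add atoms: none
Why: TEMPO oxidation under near-neutral conditions gives the α-alkoxy aldehyde without epimerisation.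

Step 15
Reactants: 25 C1′ aldehyde; 12 diethyl {2-[(4R)-4-benzyl-2-oxo-1,3-oxazolidin-3-yl]-2-oxoethyl}phosphonate
Product: 26 (E)-N-enoyl oxazolidinone
Conditions: LiCl (1.5 eq), i-Pr2NEt (1.2 eq), MeCN, rt
Reagents that add atoms: none
Why: Horner–Wadsworth–Emmons olefination under Masamune–Roush conditions is E-selective and mild enough not to epimerise the α-alkoxy aldehyde.

Step 16
Reactants: 26 (E)-N-enoyl oxazolidinone
Product: 27 saturated N-acyl oxazolidinone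
Conditions: H2 (1 atm), 5% Pd/C, pyridine (0.5 eq), EtOAc, rt
Reagents that add atoms: none
Why: Catalytic hydrogenation of the conjugated alkene; the pyridine-poisoned catalyst leaves the PMB ether intact.

Step 17
Reactants: 27 saturated N-acyl oxazolidinone; 28 acrolein
Product: 31 Evans syn-aldol adduct, via Z-boron enolate 29 (not isolated), via boron aldolate 30 (not isolated)
Conditions: n-Bu2BOTf (1.2 eq), i-Pr2NEt (1.4 eq), CH2Cl2, −78 → 0 °C; then 28 (3 eq, freshly distilled), −78 → 0 °C; pH 7 buffer, MeOH, 30% H2O2, 0 °C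
Reagents that add atoms: dibutylboron triflate, CCCCB(CCCC)OS(=O)(=O)C(F)(F)F (boron only in 29 and 30)
Why: Evans syn-aldol; the Z-boron enolate reacts through a Zimmerman–Traxler chair on the face opposite the benzyl group of the (R)-auxiliary, giving the (2R,3S)-syn adduct that becomes ring C5 (S) and C4 (R).

Step 18
Reactants: 31 Evans syn-aldol adduct
Product: 32 C4-O-TBS ether
Conditions: TBSOTf (1.3 eq), 2,6-lutidine (2 eq), CH2Cl2, −78 → 0 °C
Reagents that add atoms: tert-butyldimethylsilyl triflate, CC(C)(C)[Si](C)(C)OS(=O)(=O)C(F)(F)F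
Why: Silylation of the secondary allylic alcohol blocks retro-aldol and protects C4–OH to the end.

Step 19
Reactants: 32 C4-O-TBS ether
Product: 34 carboxylic acid, via lithium peroxycarboxylate 33 (not isolated)
Conditions: LiOH·H2O (2 eq), 30% H2O2 (6 eq), THF/H2O 3:1, 0 °C; aq. Na2SO3; 1 M HCl to pH 4, 0 °C
Reagents that add atoms: lithium hydroperoxide, [Li+].[O-]O (from LiOH and H2O2; supplies the carboxyl OH oxygen)
Why: Hydroperoxide-mediated exocyclic cleavage of the imide (Evans LiOOH protocol) does not epimerise C5, and the auxiliary is recovered.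

Step 20
Reactants: 34 carboxylic acid
Product: 36 α-diazoketone, via isobutyl mixed anhydride 35 (not isolated)
Conditions: i-BuOCOCl (1.1 eq), N-methylmorpholine (1.2 eq), THF, −20 °C; then CH2N2 (Et2O, 3 eq), −20 °C → rt
Reagents that add atoms: isobutyl chloroformate, CC(C)COC(Cl)=O (only in 35); diazomethane, C=[N+]=[N-]
Why: Arndt–Eistert homologation, first half; acylation of diazomethane by the mixed anhydride leaves the α-stereocentre untouched.

Step 21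
Reactants: 36 α-diazoketone
Product: 38 homologated Weinreb amide, via ketene 37 (not isolated)
Conditions: PhCO2Ag (10 mol%), Et3N (3 eq), MeNHOMe·HCl (2 eq), THF, −25 °C → rt, dark
Reagents that add atoms: N,O-dimethylhydroxylamine hydrochloride, CNOC.Cl
Why: Silver-catalysed Wolff rearrangement; C5 migrates with retention and the ketene is trapped by the amine, inserting the ring C6 methylene.

Step 22
Reactants: 38 homologated Weinreb amide
Product: 40 vinyl ketone, via magnesium hemiaminal chelate 39 (not isolated)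
Conditions: CH2=CHMgBr (2.5 eq), THF, −10 → 0 °C; inverse quench into cold 1 M HCl/Et2O
Reagents that add atoms: vinylmagnesium bromide, C=C[Mg]Br
Why: Weinreb ketone synthesis; the chelated tetrahedral intermediate prevents over-addition, and the acidic inverse quench suppresses aza-Michael addition to the enone.

Step 23
Reactants: 40 vinyl ketone
Product: 41 4-silyloxy-5-alkylcyclohex-2-enone
Conditions: Grubbs II (5–10 mol%), CH2Cl2 (0.005 M), 40 °C
Reagents that add atoms: none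
Why: Ring-closing metathesis of the vinyl ketone with the allylic silyl ether closes the six-membered enone without touching any stereocentre.

Step 24
Reactants: 41 4-silyloxy-5-alkylcyclohex-2-enone
Product: 42 C10′ alcohol
Conditions: DDQ (1.5 eq), CH2Cl2/pH 7 buffer 10:1, 0 °C → rt
Reagents that add atoms: none
Why: Oxidative PMB cleavage with DDQ under buffered conditions; enone, silyl ether and acetonides are inert.

Step 25
Reactants: 42 C10′ alcohol
Product: 43 C10′ acetate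
Conditions: Ac2O (3 eq), pyridine, DMAP (cat.), CH2Cl2, 0 °C → rt
Reagents that add atoms: acetic anhydride, CC(=O)OC(C)=O
Why: DMAP-catalysed acylation of the only free hydroxyl group.

Step 26
Reactants: 43 C10′ acetate
Product: 44 target
Conditions: 48% aq. HF/MeCN 1:10, 0 °C → rt; quench with MeOSiMe3
Reagents that add atoms: none
Why: Acid-mediated global deprotection (HF desilylation and hydrolysis of both acetonides); the neutral quench avoids acetyl migration and base chemistry of the hydroxy-enone.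

**Compound list**
1 | 11-bromoundecan-1-ol | OCCCCCCCCCCCBr | starting material
2 | (2-phenylethyl)magnesium bromide | Br[Mg]CCc1ccccc1 | starting material
3 | 13-phenyltridecan-1-ol | OCCCCCCCCCCCCCc1ccccc1 | intermediate
4 | 13-phenyltridecanal | O=CCCCCCCCCCCCCc1ccccc1 | intermediate
5 | (4R)-16-phenylhexadec-1-en-4-yl diisopinocampheylborinate (Ipc groups from (+)-α-pinene) | B([C@@H]1C[C@@H]2C[C@H]([C@H]1C)C2(C)C)([C@@H]1C[C@@H]2C[C@H]([C@H]1C)C2(C)C)O[C@H](CCCCCCCCCCCCc1ccccc1)CC=C | intermediate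
6 | (4R)-16-phenylhexadec-1-en-4-ol | O[C@H](CCCCCCCCCCCCc1ccccc1)CC=C | intermediate
7 | (4R)-4-[(4-methoxybenzyl)oxy]-16-phenylhexadec-1-ene | COc1ccc(CO[C@H](CCCCCCCCCCCCc2ccccc2)CC=C)cc1 | intermediate
8 | (4R)-4-[(4-methoxybenzyl)oxy]-16-phenylhexadecan-2-one (C7′–C10′ plus tail; 10′R) | COc1ccc(CO[C@H](CCCCCCCCCCCCc2ccccc2)CC(C)=O)cc1 | intermediate
9 | (4R)-4-benzyl-1,3-oxazolidin-2-one | O=C1N[C@H](Cc2ccccc2)CO1 | starting material
10 | bromoacetyl bromide | BrCC(Br)=O | starting material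
11 | (4R)-4-benzyl-3-(bromoacetyl)-1,3-oxazolidin-2-one | O=C(CBr)N1[C@H](Cc2ccccc2)COC1=O | intermediate
12 | diethyl {2-[(4R)-4-benzyl-2-oxo-1,3-oxazolidin-3-yl]-2-oxoethyl}phosphonate | CCOP(=O)(CC(=O)N1[C@H](Cc2ccccc2)COC1=O)OCC | intermediate
13 | tert-butyl 2-[(4R,6S)-6-(hydroxymethyl)-2,2-dimethyl-1,3-dioxan-4-yl]acetate (C1′–C6′; syn-diol acetonide) | CC(C)(C)OC(=O)C[C@H]1C[C@@H](CO)OC(C)(C)O1 | starting material
14 | tert-butyl 2-[(4R,6S)-6-{[(tert-butyldiphenylsilyl)oxy]methyl}-2,2-dimethyl-1,3-dioxan-4-yl]acetate | CC(C)(C)OC(=O)C[C@H]1C[C@@H](CO[Si](c2ccccc2)(c2ccccc2)C(C)(C)C)OC(C)(C)O1 | intermediate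
15 | diisobutylaluminium hemiacetal of 14 (hemiacetal carbon unassigned) | CC(C)C[Al](CC(C)C)OC(OC(C)(C)C)C[C@H]1C[C@@H](CO[Si](c2ccccc2)(c2ccccc2)C(C)(C)C)OC(C)(C)O1 | intermediate
16 | 2-[(4R,6S)-6-{[(tert-butyldiphenylsilyl)oxy]methyl}-2,2-dimethyl-1,3-dioxan-4-yl]acetaldehyde (C6′ aldehyde) | O=CC[C@H]1C[C@@H](CO[Si](c2ccccc2)(c2ccccc2)C(C)(C)C)OC(C)(C)O1 | intermediate
17 | dibutylboron enolate of 8 on the methyl side (10′R) | COc1ccc(CO[C@H](CCCCCCCCCCCCc2ccccc2)CC(=C)OB(CCCC)CCCC)cc1 | intermediate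
18 | C6′-O-dibutylboryl aldolate of 19 | COc1ccc(CO[C@H](CCCCCCCCCCCCc2ccccc2)CC(=O)C[C@H](OB(CCCC)CCCC)C[C@H]2C[C@@H](CO[Si](c3ccccc3)(c3ccccc3)C(C)(C)C)OC(C)(C)O2)cc1 | intermediate
19 | aldol adduct: 1′-OTBDPS; 2′,4′-O-isopropylidene (syn); 6′-OH; 8′-oxo; 10′-OPMB; tail (CH2)12Ph; 6′-OH anti to 10′-O and syn to 4′-O; target configuration at C2′, C4′, C6′, C10′ | COc1ccc(CO[C@H](CCCCCCCCCCCCc2ccccc2)CC(=O)C[C@H](O)C[C@H]2C[C@@H](CO[Si](c3ccccc3)(c3ccccc3)C(C)(C)C)OC(C)(C)O2)cc1 | intermediate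
20 | C6′-O-diethylboryl chelate of 19 | COc1ccc(CO[C@H](CCCCCCCCCCCCc2ccccc2)CC(=O)C[C@H](OB(CC)CC)C[C@H]2C[C@@H](CO[Si](c3ccccc3)(c3ccccc3)C(C)(C)C)OC(C)(C)O2)cc1 | intermediate
21 | sodium cyclic 6′,8′-O-diethylborate of 22 | [Na+].COc1ccc(CO[C@H](CCCCCCCCCCCCc2ccccc2)C[C@H]2C[C@@H](C[C@H]3C[C@@H](CO[Si](c4ccccc4)(c4ccccc4)C(C)(C)C)OC(C)(C)O3)O[B-](CC)(CC)O2)cc1 | intermediate
22 | 6′,8′-syn-diol (otherwise as 19); target configuration at C2′, C4′, C6′, C8′, C10′ | COc1ccc(CO[C@H](CCCCCCCCCCCCc2ccccc2)C[C@H](O)C[C@H](O)C[C@H]2C[C@@H](CO[Si](c3ccccc3)(c3ccccc3)C(C)(C)C)OC(C)(C)O2)cc1 | intermediate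
23 | 2′,4′:6′,8′-di-O-isopropylidene polyol with 1′-OTBDPS and 10′-OPMB (all centres target configuration) | COc1ccc(CO[C@H](CCCCCCCCCCCCc2ccccc2)C[C@H]2C[C@@H](C[C@H]3C[C@@H](CO[Si](c4ccccc4)(c4ccccc4)C(C)(C)C)OC(C)(C)O3)OC(C)(C)O2)cc1 | intermediate
24 | C1′ primary alcohol of 23 | COc1ccc(CO[C@H](CCCCCCCCCCCCc2ccccc2)C[C@H]2C[C@@H](C[C@H]3C[C@@H](CO)OC(C)(C)O3)OC(C)(C)O2)cc1 | intermediate
25 | C1′ aldehyde | COc1ccc(CO[C@H](CCCCCCCCCCCCc2ccccc2)C[C@H]2C[C@@H](C[C@H]3C[C@@H](C=O)OC(C)(C)O3)OC(C)(C)O2)cc1 | intermediate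
26 | (E)-enimide: C1′H=C5H–C(=O)–N of (4R)-4-benzyl-oxazolidin-2-one | COc1ccc(CO[C@H](CCCCCCCCCCCCc2ccccc2)C[C@H]2C[C@@H](C[C@H]3C[C@@H](/C=C/C(=O)N4[C@H](Cc5ccccc5)COC4=O)OC(C)(C)O3)OC(C)(C)O2)cc1 | intermediate
27 | saturated N-acyl oxazolidinone (C1′H2–C5H2–C(=O)N) | COc1ccc(CO[C@H](CCCCCCCCCCCCc2ccccc2)C[C@H]2C[C@@H](C[C@H]3C[C@@H](CCC(=O)N4[C@H](Cc5ccccc5)COC4=O)OC(C)(C)O3)OC(C)(C)O2)cc1 | intermediate
28 | acrolein (prop-2-enal) | C=CC=O | starting material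
29 | (Z)-dibutylboron enolate of 27 | COc1ccc(CO[C@H](CCCCCCCCCCCCc2ccccc2)C[C@H]2C[C@@H](C[C@H]3C[C@@H](C/C=C(\OB(CCCC)CCCC)N4[C@H](Cc5ccccc5)COC4=O)OC(C)(C)O3)OC(C)(C)O2)cc1 | intermediate
30 | C4-O-dibutylboryl aldolate of 31 | COc1ccc(CO[C@H](CCCCCCCCCCCCc2ccccc2)C[C@H]2C[C@@H](C[C@H]3C[C@@H](C[C@H]([C@@H](OB(CCCC)CCCC)C=C)C(=O)N4[C@H](Cc5ccccc5)COC4=O)OC(C)(C)O3)OC(C)(C)O2)cc1 | intermediate
31 | Evans syn-aldol adduct: imide C(=O)–C5H(C1′H2…)–C4H(OH)–CH=CH2, (2R,3S) in the acyl unit = target configuration at ring C5 and C4 | COc1ccc(CO[C@H](CCCCCCCCCCCCc2ccccc2)C[C@H]2C[C@@H](C[C@H]3C[C@@H](C[C@H]([C@@H](O)C=C)C(=O)N4[C@H](Cc5ccccc5)COC4=O)OC(C)(C)O3)OC(C)(C)O2)cc1 | intermediate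
32 | C4-O-TBS ether of 31 | COc1ccc(CO[C@H](CCCCCCCCCCCCc2ccccc2)C[C@H]2C[C@@H](C[C@H]3C[C@@H](C[C@H]([C@@H](O[Si](C)(C)C(C)(C)C)C=C)C(=O)N4[C@H](Cc5ccccc5)COC4=O)OC(C)(C)O3)OC(C)(C)O2)cc1 | intermediate
33 | lithium peroxycarboxylate from 32 | [Li+].COc1ccc(CO[C@H](CCCCCCCCCCCCc2ccccc2)C[C@H]2C[C@@H](C[C@H]3C[C@@H](C[C@H]([C@@H](O[Si](C)(C)C(C)(C)C)C=C)C(=O)O[O-])OC(C)(C)O3)OC(C)(C)O2)cc1 | intermediate
34 | carboxylic acid (C5 α-stereocentre; C4-OTBS; vinyl) | COc1ccc(CO[C@H](CCCCCCCCCCCCc2ccccc2)C[C@H]2C[C@@H](C[C@H]3C[C@@H](C[C@H]([C@@H](O[Si](C)(C)C(C)(C)C)C=C)C(O)=O)OC(C)(C)O3)OC(C)(C)O2)cc1 | intermediate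
35 | isobutyl carbonic mixed anhydride of 34 | COc1ccc(CO[C@H](CCCCCCCCCCCCc2ccccc2)C[C@H]2C[C@@H](C[C@H]3C[C@@H](C[C@H]([C@@H](O[Si](C)(C)C(C)(C)C)C=C)C(=O)OC(=O)OCC(C)C)OC(C)(C)O3)OC(C)(C)O2)cc1 | intermediate
36 | α-diazoketone | COc1ccc(CO[C@H](CCCCCCCCCCCCc2ccccc2)C[C@H]2C[C@@H](C[C@H]3C[C@@H](C[C@H]([C@@H](O[Si](C)(C)C(C)(C)C)C=C)C(=O)C=[N+]=[N-])OC(C)(C)O3)OC(C)(C)O2)cc1 | intermediate
37 | ketene (C5–CH=C=O) | COc1ccc(CO[C@H](CCCCCCCCCCCCc2ccccc2)C[C@H]2C[C@@H](C[C@H]3C[C@@H](C[C@H]([C@@H](O[Si](C)(C)C(C)(C)C)C=C)C=C=O)OC(C)(C)O3)OC(C)(C)O2)cc1 | intermediate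
38 | homologated Weinreb amide: C5–C6H2–C1(=O)N(OMe)Me | COc1ccc(CO[C@H](CCCCCCCCCCCCc2ccccc2)C[C@H]2C[C@@H](C[C@H]3C[C@@H](C[C@H]([C@@H](O[Si](C)(C)C(C)(C)C)C=C)CC(=O)N(C)OC)OC(C)(C)O3)OC(C)(C)O2)cc1 | intermediate
39 | bromomagnesium hemiaminal from 38 and vinylMgBr (C1 unassigned) | COc1ccc(CO[C@H](CCCCCCCCCCCCc2ccccc2)C[C@H]2C[C@@H](C[C@H]3C[C@@H](C[C@H]([C@@H](O[Si](C)(C)C(C)(C)C)C=C)CC(O[Mg]Br)(C=C)N(C)OC)OC(C)(C)O3)OC(C)(C)O2)cc1 | intermediate
40 | vinyl ketone: CH2=CH–C1(=O)–C6H2–C5H(C1′…)–C4H(OTBS)–CH=CH2 | COc1ccc(CO[C@H](CCCCCCCCCCCCc2ccccc2)C[C@H]2C[C@@H](C[C@H]3C[C@@H](C[C@H]([C@@H](O[Si](C)(C)C(C)(C)C)C=C)CC(=O)C=C)OC(C)(C)O3)OC(C)(C)O2)cc1 | intermediate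
41 | (4R,5S)-4-(TBS-oxy)-5-substituted cyclohex-2-enone with bis-acetonide chain and 10′-OPMB (trans ring; all centres target configuration) | COc1ccc(CO[C@H](CCCCCCCCCCCCc2ccccc2)C[C@H]2C[C@@H](C[C@H]3C[C@@H](C[C@H]4CC(=O)C=C[C@@H]4O[Si](C)(C)C(C)(C)C)OC(C)(C)O3)OC(C)(C)O2)cc1 | intermediate
42 | C10′ alcohol of 41 | O[C@H](CCCCCCCCCCCCc1ccccc1)C[C@H]1C[C@@H](C[C@H]2C[C@@H](C[C@H]3CC(=O)C=C[C@@H]3O[Si](C)(C)C(C)(C)C)OC(C)(C)O2)OC(C)(C)O1 | intermediate
43 | C10′ acetate | CC(=O)O[C@H](CCCCCCCCCCCCc1ccccc1)C[C@H]1C[C@@H](C[C@H]2C[C@@H](C[C@H]3CC(=O)C=C[C@@H]3O[Si](C)(C)C(C)(C)C)OC(C)(C)O2)OC(C)(C)O1 | intermediate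
44 | target: (4R,5S)-4-hydroxy-5-[(2′R,4′R,6′R,8′R,10′R)-10′-acetoxy-2′,4′,6′,8′-tetrahydroxy-22′-phenyldocosyl]cyclohex-2-en-1-one | CC(=O)O[C@H](CCCCCCCCCCCCc1ccccc1)C[C@H](O)C[C@H](O)C[C@H](O)C[C@H](O)C[C@H]1CC(=O)C=C[C@@H]1O | target

**Totals**
Total steps: 26. Longest linear sequence: 22 steps (steps 1–5, then 10–26).

**Three steps most likely to fail, with fallbacks**

Step 10 (fragment-coupling aldol; the diastereomer ratio or conversion may suffer with the β-alkoxy aldehyde). The fallback builds the same C6′–C10′ array in the reverse sense. It sets out from aldehyde 16 (and aldehyde 4) and returns at 23. Brown allylboration of 16 with the same (+)-α-pinene-derived allylborane gives the C6′ homoallylic alcohol F1, with C6′ set by the reagent. NaH/PMBCl gives the C6′ PMB ether F2, and Wacker oxidation gives the C8′ methyl ketone F3. Its dibutylboron enolate adds to 4 in a 1,5-anti aldol (now from the C6′ ether to C10′) to give the C10′-hydroxy ketone F4. Me4NBH(OAc)3 (Evans–Saksena, hydroxyl-directed 1,3-anti reduction) gives the 8′,10′-anti diol F5. DDQ removes the PMB group to give the 6′,8′,10′-triol F6. 2,2-Dimethoxypropane/PPTS under thermodynamic control ketalises only the syn 6′,8′-diol (the anti 8′,10′ acetonide would need a twist-boat) to give the C10′-hydroxy bis-acetonide F7. NaH/PMBCl then gives 23.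

Step 22 (the vinyl ketone is prone to aza-Michael addition and polymerisation, and the following RCM uses an electron-poor alkene). The fallback sets out from Weinreb amide 38 and returns at 41. DIBAL-H at −78 °C gives the homologated aldehyde F8. Vinylmagnesium bromide gives the allylic alcohol F9 as a mixture of C1 epimers, which does not matter. RCM with Grubbs II on these two unhindered terminal alkenes gives the cyclohexenol F10. Dess–Martin periodinane (or MnO2) oxidises the allylic alcohol to enone 41.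

Step 26 (acidic global deprotection in the presence of the acetate and the γ-hydroxy-enone: acyl migration, oxa-Michael addition or elimination are possible). The fallback sets out from 41 and returns at 44, moving the acidic deprotection ahead of acetylation. Aqueous HF/MeCN on 41 removes TBS and both acetonides while the PMB ether is still in place and no acetate is present, giving the PMB-protected pentaol F11. TESOTf/2,6-lutidine gives the penta-TES ether F12. DDQ gives the C10′ alcohol F13. Ac2O/DMAP gives the penta-TES acetate F14. Buffered HF·pyridine/pyridine in THF at 0 °C then removes the five TES groups under almost neutral conditions to give 44.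

**Further compounds**
F1 | step 10 | C6′ homoallylic alcohol from 16 (C6′ target configuration; 1′-OTBDPS; 2′,4′-acetonide) | C=CC[C@H](O)C[C@H]1C[C@@H](CO[Si](c2ccccc2)(c2ccccc2)C(C)(C)C)OC(C)(C)O1
F2 | step 10 | C6′ PMB ether of F1 | C=CC[C@H](OCc1ccc(OC)cc1)C[C@H]1C[C@@H](CO[Si](c2ccccc2)(c2ccccc2)C(C)(C)C)OC(C)(C)O1
F3 | step 10 | C8′ methyl ketone with C6′-OPMB | CC(=O)C[C@H](OCc1ccc(OC)cc1)C[C@H]1C[C@@H](CO[Si](c2ccccc2)(c2ccccc2)C(C)(C)C)OC(C)(C)O1
F4 | step 10 | C10′-hydroxy C8′-ketone (10′-OH anti to 6′-OPMB) | O[C@H](CCCCCCCCCCCCc1ccccc1)CC(=O)C[C@H](OCc1ccc(OC)cc1)C[C@H]1C[C@@H](CO[Si](c2ccccc2)(c2ccccc2)C(C)(C)C)OC(C)(C)O1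
F5 | step 10 | 8′,10′-anti diol with C6′-OPMB | O[C@H](CCCCCCCCCCCCc1ccccc1)C[C@H](O)C[C@H](OCc1ccc(OC)cc1)C[C@H]1C[C@@H](CO[Si](c2ccccc2)(c2ccccc2)C(C)(C)C)OC(C)(C)O1
F6 | step 10 | 6′,8′,10′-triol | O[C@H](CCCCCCCCCCCCc1ccccc1)C[C@H](O)C[C@H](O)C[C@H]1C[C@@H](CO[Si](c2ccccc2)(c2ccccc2)C(C)(C)C)OC(C)(C)O1
F7 | step 10 | C10′-hydroxy 2′,4′:6′,8′-bis-acetonide (1′-OTBDPS) | O[C@H](CCCCCCCCCCCCc1ccccc1)C[C@H]1C[C@@H](C[C@H]2C[C@@H](CO[Si](c3ccccc3)(c3ccccc3)C(C)(C)C)OC(C)(C)O2)OC(C)(C)O1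
F8 | step 22 | homologated aldehyde (C1 = CHO) from 38 | COc1ccc(CO[C@H](CCCCCCCCCCCCc2ccccc2)C[C@H]2C[C@@H](C[C@H]3C[C@@H](C[C@H]([C@@H](O[Si](C)(C)C(C)(C)C)C=C)CC=O)OC(C)(C)O3)OC(C)(C)O2)cc1
F9 | step 22 | allylic alcohol (C1 carbinol as both epimers) | COc1ccc(CO[C@H](CCCCCCCCCCCCc2ccccc2)C[C@H]2C[C@@H](C[C@H]3C[C@@H](C[C@H]([C@@H](O[Si](C)(C)C(C)(C)C)C=C)CC(O)C=C)OC(C)(C)O3)OC(C)(C)O2)cc1
F10 | step 22 | cyclohex-2-en-1-ol (C1 epimers; 4-OTBS; 5-alkyl) | COc1ccc(CO[C@H](CCCCCCCCCCCCc2ccccc2)C[C@H]2C[C@@H](C[C@H]3C[C@@H](C[C@H]4CC(O)C=C[C@@H]4O[Si](C)(C)C(C)(C)C)OC(C)(C)O3)OC(C)(C)O2)cc1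
F11 | step 26 | 10′-O-PMB pentaol enone | COc1ccc(CO[C@H](CCCCCCCCCCCCc2ccccc2)C[C@H](O)C[C@H](O)C[C@H](O)C[C@H](O)C[C@H]2CC(=O)C=C[C@@H]2O)cc1
F12 | step 26 | penta-TES ether of F11 | COc1ccc(CO[C@H](CCCCCCCCCCCCc2ccccc2)C[C@H](O[Si](CC)(CC)CC)C[C@H](O[Si](CC)(CC)CC)C[C@H](O[Si](CC)(CC)CC)C[C@H](O[Si](CC)(CC)CC)C[C@H]2CC(=O)C=C[C@@H]2O[Si](CC)(CC)CC)cc1
F13 | step 26 | penta-TES C10′ alcohol | O[C@H](CCCCCCCCCCCCc1ccccc1)C[C@H](O[Si](CC)(CC)CC)C[C@H](O[Si](CC)(CC)CC)C[C@H](O[Si](CC)(CC)CC)C[C@H](O[Si](CC)(CC)CC)C[C@H]1CC(=O)C=C[C@@H]1O[Si](CC)(CC)CC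
F14 | step 26 | penta-TES C10′ acetate | CC(=O)O[C@H](CCCCCCCCCCCCc1ccccc1)C[C@H](O[Si](CC)(CC)CC)C[C@H](O[Si](CC)(CC)CC)C[C@H](O[Si](CC)(CC)CC)C[C@H](O[Si](CC)(CC)CC)C[C@H]1CC(=O)C=C[C@@H]1O[Si](CC)(CC)CC
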